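The target is a (4→6)-linked dimer of a (2S)-4',7-dihydroxyflavan (upper unit) and (−)-epiafzelechin (lower unit). Everything rests on building ring C of the lower unit by a base-triggered [4+2]-type annulation: the C2–O1 atoms come from the carbonyl group of 4-(benzyloxy)benzaldehyde, C3 is the enolate carbon of an α-methoxy ketone, and C8a of ring A is an aryl fluoride activated by that temporary C4 ketone. One operation (aldol addition, then intramolecular SNAr) forms C2–C3 and O1–C8a. The precursor is an open 2-fluoroaryl ketone; a carbonyl transposition and a dynamic kinetic resolution then set the cis-2,3 centres, and a C8-blocked Friedel–Crafts coupling joins the upper unit.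

Key step: step 3

Remark: the sense of induction of the chiral catalyst in step 8 is assigned from the accepted models for this catalyst family; the ligand antipode would be used if the opposite sense were found. In step 5 the ligand enantiomer that gives 13 is chosen by trial.

Step 1
Reactants: 1 5-fluororesorcinol; 2 benzyl bromide (2.2 equiv in total)
Product: 3 1,3-bis(benzyloxy)-5-fluorobenzene
Conditions: BnBr (2.2 equiv), K2CO3 (2.5 equiv), DMF, 60 °C
Reagents that add atoms: benzyl bromide (the second equivalent), BrCc1ccccc1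
Why: Twofold Williamson ether synthesis, each phenol taking up one equivalent of benzyl bromide; no stereocentre is involved.

Step 2
Reactants: 3 1,3-bis(benzyloxy)-5-fluorobenzene; 4 methoxyacetic acid
Product: 5 1-[2,4-bis(benzyloxy)-6-fluorophenyl]-2-methoxyethan-1-one
Conditions: (CF3CO)2O, H3PO4 (cat.), MeCN, 0 °C to rt
Reagents that add atoms: none
Why: Friedel–Crafts acylation through the mixed trifluoroacetic anhydride should occur para to one benzyloxy group and ortho to fluorine, the less hindered activated position, and no metal Lewis acid is present that could cleave the benzyl ethers.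

Step 3
Reactants: 5 1-[2,4-bis(benzyloxy)-6-fluorophenyl]-2-methoxyethan-1-one; 6 4-(benzyloxy)benzaldehyde
Product: 9 5,7-bis(benzyloxy)-2-[4-(benzyloxy)phenyl]-3-methoxychroman-4-one (racemic cis/trans mixture), via lithium enolate 7 (not isolated), via lithium aldolate 8 (not isolated)
Conditions: LiN(SiMe3)2 (1.0 equiv), THF, −78 °C; 6; then DMPU, −78 to 40 °C
Reagents that add atoms: none
Why: The lithium (Z)-enolate 7 adds to the non-enolisable aldehyde 6 (aldol addition, C2–C3), and the resulting alkoxide 8 displaces the fluoride at C8a by addition–elimination through a Meisenheimer complex stabilised by the ortho C4 carbonyl (intramolecular SNAr, O1–C8a). The closest known reaction type is the tandem aldol/SNAr annulation of ortho-fluoroaryl ketones, together with the SNAr closure of chroman-4-ones. Ring C, the only ring formed, closes in the 6-exo-trig mode. C2 and C3 arise without control as a racemic cis/trans mixture, which is harmless because C3 becomes sp2 in step 4 and C2 becomes epimerisable and is fixed by the catalyst in step 5. The step needs addition rather than dehydration and O-arylation at C8a only: the base is consumed as LiF, 6 cannot enolise, and the fluoride ortho to the ketone is the only leaving group.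

Step 4
Reactants: 9 5,7-bis(benzyloxy)-2-[4-(benzyloxy)phenyl]-3-methoxychroman-4-one
Product: 12 5,7-bis(benzyloxy)-2-[4-(benzyloxy)phenyl]chroman-3-one (racemic), via benzylic alcohol 10 (not isolated), via enol ether 11 (not isolated)
Conditions: NaBH4, THF/MeOH, 0 °C; then p-TsOH·H2O (cat.), THF/H2O, rt to 40 °C, dilute
Reagents that add atoms: water, O
Why: Borohydride reduction, acid-promoted ionisation at C4 (stabilised by the 5- and 7-oxygen atoms), loss of H3 to the enol ether and its hydrolysis amount to a 1,2-carbonyl transposition of the kind used to make 2-tetralones from 2-alkoxy-1-tetralones; C3 becomes sp2 and C2 stays racemic.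

Step 5
Reactants: 12 5,7-bis(benzyloxy)-2-[4-(benzyloxy)phenyl]chroman-3-one
Product: 13 (2R,3R)-5,7-bis(benzyloxy)-2-[4-(benzyloxy)phenyl]chroman-3-ol (tri-O-benzyl-(−)-epiafzelechin)
Conditions: RuCl(p-cymene)(TsDPEN) (2 mol%, the enantiomer that delivers the (2R,3R) alcohol), HCO2H/Et3N (5:2), CH2Cl2, 30 °C
Reagents that add atoms: none
Why: Noyori-type asymmetric transfer hydrogenation with dynamic kinetic resolution: C2 (alpha to the ketone, benzylic and oxygen-substituted) should epimerise under Et3N faster than the ketone is reduced, and hydride delivery anti to the C2 aryl group to the matched enantiomer sets C3 (R) and with it C2 (R), 2,3-cis.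

Step 6
Reactants: 13 (2R,3R)-5,7-bis(benzyloxy)-2-[4-(benzyloxy)phenyl]chroman-3-ol
Product: 14 (2R,3R)-5,7-bis(benzyloxy)-2-[4-(benzyloxy)phenyl]-8-bromochroman-3-ol
Conditions: N-bromosuccinimide (1.0 equiv), CH2Cl2, −78 to 0 °C
Reagents that add atoms: N-bromosuccinimide, O=C1CCC(=O)N1Br
Why: Electrophilic aromatic bromination of the 5,7-dialkoxy ring A should go to C8, the more reactive position in benzylated flavan-3-ols, and so blocks C8 for step 10; no stereocentre is touched.

Step 7
Reactants: 15 7-hydroxy-4H-chromen-4-one; 2 benzyl bromide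
Product: 16 7-(benzyloxy)-4H-chromen-4-one
Conditions: K2CO3, acetone, reflux
Reagents that add atoms: none
Why: Williamson ether synthesis of the phenol; the carbonate base is too weak to open the chromone ring.

Step 8
Reactants: 16 7-(benzyloxy)-4H-chromen-4-one; 17 [4-(benzyloxy)phenyl]boronic acid
Product: 18 (2S)-7-(benzyloxy)-2-[4-(benzyloxy)phenyl]chroman-4-one
Conditions: Pd(OCOCF3)2 (5 mol%), (R)-t-BuPyOx (6 mol%), NH4PF6, H2O, ClCH2CH2Cl, 60 °C
Reagents that add atoms: none
Why: Palladium-catalysed asymmetric conjugate addition of an arylboronic acid to a chromone (pyridine-oxazoline ligand): insertion of C2=C3 into the aryl–palladium bond from the enantioface selected by the ligand sets C2 (S), and the non-basic medium avoids ring opening of the flavanone.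

Step 9
Reactants: 18 (2S)-7-(benzyloxy)-2-[4-(benzyloxy)phenyl]chroman-4-one
Product: 19 (2S,4S)-7-(benzyloxy)-2-[4-(benzyloxy)phenyl]chroman-4-ol
Conditions: NaBH4, THF/MeOH, 0 °C
Reagents that add atoms: none
Why: Borohydride reduction with axial hydride delivery should give mainly the 2,4-cis alcohol; this centre is destroyed on ionisation in step 10, so its configuration does not matter.

Step 10
Reactants: 14 (2R,3R)-5,7-bis(benzyloxy)-2-[4-(benzyloxy)phenyl]-8-bromochroman-3-ol; 19 (2S,4S)-7-(benzyloxy)-2-[4-(benzyloxy)phenyl]chroman-4-ol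
Product: 21 (2R,3R)-5,7-bis(benzyloxy)-6-{(2S,4R)-7-(benzyloxy)-2-[4-(benzyloxy)phenyl]chroman-4-yl}-2-[4-(benzyloxy)phenyl]-8-bromochroman-3-ol, via flavan-4-yl cation 20 (not isolated)
Conditions: BF3·OEt2 (0.3 equiv), CH2Cl2, −40 to 0 °C, slow addition of 19 to excess 14
Reagents that add atoms: none
Why: Lewis-acid ionisation of the benzylic alcohol gives the cation 20, stabilised by O1 and the 7-benzyloxy group, which alkylates C6 of ring A of 14 (Friedel–Crafts alkylation as in proanthocyanidin synthesis) because C8 is blocked by bromine; axial attack anti to the equatorial C2 aryl group should set the 2,4-trans (4R) centre.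

Step 11
Reactants: 21 (2R,3R)-5,7-bis(benzyloxy)-6-{(2S,4R)-7-(benzyloxy)-2-[4-(benzyloxy)phenyl]chroman-4-yl}-2-[4-(benzyloxy)phenyl]-8-bromochroman-3-ol
Product: 22 (2R,3R)-6-[(2S,4R)-7-hydroxy-2-(4-hydroxyphenyl)chroman-4-yl]-2-(4-hydroxyphenyl)chroman-3,5,7-triol (CNP0167324.2)
Conditions: H2 (1 atm), Pd(OH)2/C, Et3N, THF/MeOH, rt
Reagents that add atoms: none
Why: Hydrogenolysis of the five benzyl ethers and hydrodebromination at C8 in one operation; under these mild buffered conditions the flavan C2–O1 bonds and the interflavan bond should survive and no stereocentre is affected.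

Compound list
1 | 5-fluororesorcinol (5-fluorobenzene-1,3-diol) | Oc1cc(O)cc(F)c1 | starting material
2 | benzyl bromide | BrCc1ccccc1 | starting material
3 | 1,3-bis(benzyloxy)-5-fluorobenzene | Fc1cc(OCc2ccccc2)cc(OCc2ccccc2)c1 | intermediate
4 | methoxyacetic acid | COCC(=O)O | starting material
5 | 1-[2,4-bis(benzyloxy)-6-fluorophenyl]-2-methoxyethan-1-one | COCC(=O)c1c(F)cc(OCc2ccccc2)cc1OCc1ccccc1 | intermediate
6 | 4-(benzyloxy)benzaldehyde | O=Cc1ccc(OCc2ccccc2)cc1 | starting material
7 | lithium (Z)-enolate of 5 | [Li+].CO/C=C(\[O-])c1c(F)cc(OCc2ccccc2)cc1OCc1ccccc1 | intermediate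
8 | lithium 3-[2,4-bis(benzyloxy)-6-fluorophenyl]-1-[4-(benzyloxy)phenyl]-2-methoxy-3-oxopropan-1-olate (racemic, syn/anti mixture, no configuration specified) | [Li+].COC(C([O-])c1ccc(OCc2ccccc2)cc1)C(=O)c1c(F)cc(OCc2ccccc2)cc1OCc1ccccc1 | intermediate
9 | 5,7-bis(benzyloxy)-2-[4-(benzyloxy)phenyl]-3-methoxychroman-4-one (racemic, cis/trans mixture, no configuration specified) | COC1C(=O)c2c(OCc3ccccc3)cc(OCc3ccccc3)cc2OC1c1ccc(OCc2ccccc2)cc1 | intermediate
10 | 5,7-bis(benzyloxy)-2-[4-(benzyloxy)phenyl]-3-methoxychroman-4-ol (stereoisomer mixture, no configuration specified) | COC1C(O)c2c(OCc3ccccc3)cc(OCc3ccccc3)cc2OC1c1ccc(OCc2ccccc2)cc1 | intermediate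
11 | 5,7-bis(benzyloxy)-2-[4-(benzyloxy)phenyl]-3-methoxy-2H-chromene (racemic) | COC1=Cc2c(OCc3ccccc3)cc(OCc3ccccc3)cc2OC1c1ccc(OCc2ccccc2)cc1 | intermediate
12 | 5,7-bis(benzyloxy)-2-[4-(benzyloxy)phenyl]chroman-3-one (racemic) | O=C1Cc2c(OCc3ccccc3)cc(OCc3ccccc3)cc2OC1c1ccc(OCc2ccccc2)cc1 | intermediate
13 | (2R,3R)-5,7-bis(benzyloxy)-2-[4-(benzyloxy)phenyl]chroman-3-ol | O[C@@H]1Cc2c(OCc3ccccc3)cc(OCc3ccccc3)cc2O[C@@H]1c1ccc(OCc2ccccc2)cc1 | intermediate
14 | (2R,3R)-5,7-bis(benzyloxy)-2-[4-(benzyloxy)phenyl]-8-bromochroman-3-ol | O[C@@H]1Cc2c(OCc3ccccc3)cc(OCc3ccccc3)c(Br)c2O[C@@H]1c1ccc(OCc2ccccc2)cc1 | intermediate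
15 | 7-hydroxy-4H-chromen-4-one | O=c1ccoc2cc(O)ccc12 | starting material
16 | 7-(benzyloxy)-4H-chromen-4-one | O=c1ccoc2cc(OCc3ccccc3)ccc12 | intermediate
17 | [4-(benzyloxy)phenyl]boronic acid | OB(O)c1ccc(OCc2ccccc2)cc1 | starting material
18 | (2S)-7-(benzyloxy)-2-[4-(benzyloxy)phenyl]chroman-4-one | O=C1C[C@@H](c2ccc(OCc3ccccc3)cc2)Oc2cc(OCc3ccccc3)ccc12 | intermediate
19 | (2S,4S)-7-(benzyloxy)-2-[4-(benzyloxy)phenyl]chroman-4-ol (2,4-cis) | O[C@H]1C[C@@H](c2ccc(OCc3ccccc3)cc2)Oc2cc(OCc3ccccc3)ccc12 | intermediate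
20 | (2S)-7-(benzyloxy)-2-[4-(benzyloxy)phenyl]chroman-4-ylium hydroxytrifluoroborate | O[B-](F)(F)F.[CH+]1C[C@@H](c2ccc(OCc3ccccc3)cc2)Oc2cc(OCc3ccccc3)ccc12 | intermediate
21 | (2R,3R)-5,7-bis(benzyloxy)-6-{(2S,4R)-7-(benzyloxy)-2-[4-(benzyloxy)phenyl]chroman-4-yl}-2-[4-(benzyloxy)phenyl]-8-bromochroman-3-ol | c1ccccc1COc1ccc([C@@H]2C[C@@H](c3c(OCc5ccccc5)c(Br)c4c(c3OCc3ccccc3)C[C@@H](O)[C@@H](c3ccc(OCc5ccccc5)cc3)O4)c3ccc(OCc4ccccc4)cc3O2)cc1 | intermediate
22 | (2R,3R)-6-[(2S,4R)-7-hydroxy-2-(4-hydroxyphenyl)chroman-4-yl]-2-(4-hydroxyphenyl)chroman-3,5,7-triol (CNP0167324.2) | Oc1ccc([C@@H]2C[C@@H](c3c(O)cc4c(c3O)C[C@@H](O)[C@@H](c3ccc(O)cc3)O4)c3ccc(O)cc3O2)cc1 | target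

Total step count: 11. Longest linear sequence: 8 steps (steps 1 to 6, 10 and 11); steps 7 to 9 form the convergent branch.

Steps most likely to fail

Step 3. The aldolate may revert to 5 and 6 or lose water to the α-methoxychalcone while fluoride displacement at the twisted, donor-substituted aryl ketone is slow, and residual amide base may convert 6 into its silylimine. The fallback sets out from 5. Its enolate (LiN(SiMe3)2, 2.2 equiv, THF, −78 °C) is C-acylated with 4-(benzyloxy)benzoyl chloride to give 1-[2,4-bis(benzyloxy)-6-fluorophenyl]-3-[4-(benzyloxy)phenyl]-2-methoxypropane-1,3-dione F1. On warming with K2CO3 in DMF the enolate oxygen of F1 displaces the fluoride, the established flavone synthesis from ortho-fluoroaryl ketones, to give 5,7-bis(benzyloxy)-2-[4-(benzyloxy)phenyl]-3-methoxy-4H-chromen-4-one F2. Conjugate reduction of F2 with LiBH(s-Bu)3 in THF at −78 °C then gives 9, where the route is rejoined.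

Step 10. Attack at C6, flanked by two benzyloxy groups, may be slow, so that self-alkylation of the upper unit, attack on a ring B, or poor facial selectivity at C4 takes over. The fallback sets out from 14 and builds the upper heterocycle on C6 with catalyst control at each centre. Vilsmeier formylation (POCl3, DMF, then aqueous NaOAc) at the only free position of ring A gives (2R,3R)-5,7-bis(benzyloxy)-2-[4-(benzyloxy)phenyl]-8-bromo-3-hydroxychroman-6-carbaldehyde F5. Claisen–Schmidt condensation with 4'-(benzyloxy)acetophenone (KOH, EtOH/THF) gives the (E)-chalcone F6. Rhodium-catalysed asymmetric 1,4-addition of [4-(benzyloxy)-2-hydroxyphenyl]boronic acid ([RhCl(C2H4)2]2, chiral diene ligand, KOH, dioxane/H2O) sets the diarylmethine centre and gives the β,β-diaryl ketone F7. Reduction with (S)-Me-CBS oxazaborolidine and BH3·SMe2 gives the (R)-benzylic alcohol F8. Mitsunobu cyclisation (PPh3, DIAD, THF) of the phenol onto the benzylic carbinol with inversion then closes the upper ring and gives 21, where the route is rejoined.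

Step 5. Epimerisation at C2 may be slower than reduction, or facial control may be mismatched, leading to low enantiomeric purity or to the trans alcohol. The fallback sets out from 12. Reduction with LiBH(s-Bu)3 (THF, −78 °C), which attacks anti to the C2 aryl group, gives the racemic 2,3-cis alcohol F3. Esterification with (R)-2-methoxy-2-phenylacetic acid (DCC, DMAP, CH2Cl2) and chromatographic separation of the diastereomers gives the (2R,3R) ester F4. Saponification (LiOH, THF/H2O) then gives 13, where the route is rejoined.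

Further compounds
F1 | step 3 | 1-[2,4-bis(benzyloxy)-6-fluorophenyl]-3-[4-(benzyloxy)phenyl]-2-methoxypropane-1,3-dione | COC(C(=O)c1ccc(OCc2ccccc2)cc1)C(=O)c1c(F)cc(OCc2ccccc2)cc1OCc1ccccc1
F2 | step 3 | 5,7-bis(benzyloxy)-2-[4-(benzyloxy)phenyl]-3-methoxy-4H-chromen-4-one | COc1c(-c2ccc(OCc3ccccc3)cc2)oc2cc(OCc3ccccc3)cc(OCc3ccccc3)c2c1=O
F3 | step 5 | racemic cis-5,7-bis(benzyloxy)-2-[4-(benzyloxy)phenyl]chroman-3-ol (both enantiomers written) | O[C@@H]1Cc2c(OCc3ccccc3)cc(OCc3ccccc3)cc2O[C@@H]1c1ccc(OCc2ccccc2)cc1.O[C@H]1Cc2c(OCc3ccccc3)cc(OCc3ccccc3)cc2O[C@H]1c1ccc(OCc2ccccc2)cc1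
F4 | step 5 | (2R,3R)-5,7-bis(benzyloxy)-2-[4-(benzyloxy)phenyl]chroman-3-yl (R)-2-methoxy-2-phenylacetate | CO[C@@H](C(=O)O[C@@H]1Cc2c(OCc3ccccc3)cc(OCc3ccccc3)cc2O[C@@H]1c1ccc(OCc2ccccc2)cc1)c1ccccc1
F5 | step 10 | (2R,3R)-5,7-bis(benzyloxy)-2-[4-(benzyloxy)phenyl]-8-bromo-3-hydroxychroman-6-carbaldehyde | O[C@@H]1Cc2c(OCc3ccccc3)c(C=O)c(OCc3ccccc3)c(Br)c2O[C@@H]1c1ccc(OCc2ccccc2)cc1
F6 | step 10 | (E)-chalcone from F5 and 4'-(benzyloxy)acetophenone | O[C@@H]1Cc2c(OCc3ccccc3)c(/C=C/C(=O)c3ccc(OCc4ccccc4)cc3)c(OCc3ccccc3)c(Br)c2O[C@@H]1c1ccc(OCc2ccccc2)cc1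
F7 | step 10 | β,β-diaryl ketone from 1,4-addition of the 4-(benzyloxy)-2-hydroxyphenyl group to F6 (methine configured as C4 of the upper unit in 21) | O[C@@H]1Cc2c(OCc3ccccc3)c([C@H](CC(=O)c3ccc(OCc4ccccc4)cc3)c3ccc(OCc4ccccc4)cc3O)c(OCc3ccccc3)c(Br)c2O[C@@H]1c1ccc(OCc2ccccc2)cc1
F8 | step 10 | (R)-benzylic alcohol from reduction of F7 | O[C@@H]1Cc2c(OCc3ccccc3)c([C@H](C[C@@H](O)c3ccc(OCc4ccccc4)cc3)c3ccc(OCc4ccccc4)cc3O)c(OCc3ccccc3)c(Br)c2O[C@@H]1c1ccc(OCc2ccccc2)cc1
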